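**Retrosynthetic overview**
- The target is reached by fluoride cleavage of the 7-O-triisopropylsilyl ether of the (S)-flavanone; the silyl group is the only protecting group carried through the key step.
- The strategy rests on C2 of ring C (the pyranone): a benzylic CH bearing O1 and the phenyl ring B, next to the C3 methylene alpha to the C4 ketone. The C2–C3 bond is therefore cut back to a C3 ketocarbenoid (from an aryl diazomethyl ketone) and one benzylic C–H of an O1-benzyl ether.
- Enantioselective carbenoid C–H insertion closes ring C, the only ring made in the route; rings A and B come from the starting materials.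
- The diazoketone comes from the methyl ketone by detrifluoroacetylative diazo transfer; the methyl ketone comes from 2,4-dihydroxy-3,5-diprenylacetophenone by 4-O-silylation and 2-O-benzylation.
- The diprenyl ketone comes from 2,4-dihydroxyacetophenone by 3,5-diiodination and twofold Stille prenylation.

Key step: step 6

Assumption: the sense of induction of Rh2(BSP)4 on this substrate cannot be predicted with confidence and is checked in the first run; the catalyst is used as the enantiomer that delivers the (S)-flavanone.

**Step 1**
Reactants: 1 2,4-dihydroxyacetophenone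
Product: 2 2,4-dihydroxy-3,5-diiodoacetophenone
Conditions: NIS (2.1 equiv), TsOH·H2O (10 mol %), MeCN, 0 °C to rt, dark
Reagents that add atoms: N-iodosuccinimide, O=C1CCC(=O)N1I
Why: Electrophilic aromatic iodination, in which C3 and C5 are the two ring positions ortho or para to both hydroxyl groups, so two equivalents of iodonium should fill exactly these sites and leave the acetyl group alone.

**Step 2**
Reactants: 2 2,4-dihydroxy-3,5-diiodoacetophenone, 3 tributyl(3-methylbut-2-enyl)stannane
Product: 4 2,4-dihydroxy-3,5-bis(3-methylbut-2-enyl)acetophenone
Conditions: Pd(PPh3)4 (10 mol %), 3 (3 equiv), degassed DMF, 90 °C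
Reagents that add atoms: none
Why: Twofold Stille cross-coupling, in which zerovalent palladium inserts into both aryl–iodine bonds, the prenyl group is handed over from tin and reductive elimination at the unhindered primary allyl terminus should give the linear 3-methylbut-2-enyl arene at both positions, the neutral conditions tolerating the free phenols and the ketone.

**Step 3**
Reactants: 4 2,4-dihydroxy-3,5-bis(3-methylbut-2-enyl)acetophenone
Product: 5 2-hydroxy-3,5-bis(3-methylbut-2-enyl)-4-(triisopropylsilyloxy)acetophenone
Conditions: TIPSOTf (1.05 equiv), 2,6-lutidine (2 equiv), CH2Cl2, −78 to 0 °C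
Reagents that add atoms: triisopropylsilyl trifluoromethanesulfonate, CC(C)[Si](OS(=O)(=O)C(F)(F)F)(C(C)C)C(C)C
Why: Chemoselective O-silylation, in which the 4-hydroxyl is the more acidic and more nucleophilic one while the 2-hydroxyl is locked in a hydrogen bond to the acetyl oxygen, so one equivalent of silyl triflate should cap O4 only; the bulky triisopropylsilyl group is chosen because it should withstand the carbonate, amide-base and amine conditions of steps 4 and 5 better than a smaller silyl group.

**Step 4**
Reactants: 5 2-hydroxy-3,5-bis(3-methylbut-2-enyl)-4-(triisopropylsilyloxy)acetophenone, 6 benzyl bromide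
Product: 7 2-benzyloxy-3,5-bis(3-methylbut-2-enyl)-4-(triisopropylsilyloxy)acetophenone
Conditions: K2CO3 (3 equiv), 6 (1.5 equiv), Bu4NI (cat.), dry DMF, 50 °C
Reagents that add atoms: none
Why: Williamson ether synthesis, in which carbonate in warm DMF breaks the chelate and the phenoxide displaces bromide from benzyl bromide, installing the O-benzyl group whose CH2 becomes C2 of the flavanone.

**Step 5**
Reactants: 7 2-benzyloxy-3,5-bis(3-methylbut-2-enyl)-4-(triisopropylsilyloxy)acetophenone
Product: 9 1-[2-benzyloxy-3,5-bis(3-methylbut-2-enyl)-4-(triisopropylsilyloxy)phenyl]-2-diazoethanone, via trifluoroacetyl diketone 8 (not isolated)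
Conditions: LiN(SiMe3)2 (1.1 equiv), THF, −78 °C; CF3CO2CH2CF3 (1.2 equiv), −78 °C; cold 5% aq HCl work-up; then MsN3 (1.5 equiv), Et3N (1.5 equiv), H2O (1 equiv), MeCN, rt
Reagents that add atoms: 2,2,2-trifluoroethyl trifluoroacetate, O=C(OCC(F)(F)F)C(F)(F)F (trifluoroacetyl group of 8); methanesulfonyl azide, CS(=O)(=O)N=[N+]=[N-] (diazo nitrogens of 9)
Why: Detrifluoroacetylative diazo transfer (Danheiser procedure), in which Claisen trifluoroacetylation of the methyl ketone enolate gives the activated 1,3-diketone 8, which should take up the diazo group from the sulfonyl azide (Regitz transfer) and pass its trifluoroacetyl group to the sulfonamide nitrogen, conditions that leave the aryl silyl ether, the benzyl ether and the prenyl alkenes untouched.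

**Step 6**
Reactants: 9 1-[2-benzyloxy-3,5-bis(3-methylbut-2-enyl)-4-(triisopropylsilyloxy)phenyl]-2-diazoethanone
Product: 10 (S)-6,8-bis(3-methylbut-2-enyl)-7-(triisopropylsilyloxy)flavanone
Conditions: Rh2(BSP)4 [dirhodium tetrakis(N-benzenesulfonylprolinate), 2 mol %, enantiomer matched to the required C2 configuration], CH2Cl2, 0 °C to rt, 9 added by syringe pump over 4 h (final 0.01 M)
Reagents that add atoms: none
Why: Rhodium-carbenoid intramolecular C–H insertion, the known way from 2-alkoxyaryl diazoketones to 2-substituted chroman-4-ones under chiral dirhodium carboxylate catalysis: the divalent rhodium dimer expels N2 from 9 and the resulting electrophilic ketocarbenoid at the future C3 should take up one benzylic C–H bond of the O-benzyl group in a concerted, asynchronous three-centre transition state with partial hydride shift to the carbenoid carbon, forming C2–C3 and releasing the catalyst. Ring C closes in the 1,6-insertion mode (carbenoid carbon, C4, C4a, C8a, O1, benzylic carbon), a six-membered ring since the atom in the 1,5-relationship to the carbenoid carbon is O1, which has no hydrogen to offer. The new stereocentre C2 is controlled by the catalyst, whose chiral prolinate ligands around the rhodium–carbene distinguish the two enantiotopic benzylic hydrogens. The step needs chemoselectivity for C–H insertion over oxonium ylide formation with [1,2]-benzyl shift, over carbene dimerisation and over alkene cyclopropanation; the substrate helps because the only C–H within reach is doubly activated (benzylic and alpha to oxygen), O1 is a weakly nucleophilic aryl ether oxygen ortho to the acyl group, both prenyl groups sit meta to the acyl group and cannot reach the carbenoid, and slow addition at high dilution holds back the bimolecular paths. The medium contains no acid or base, so C2 should not epimerise once formed.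

**Step 7**
Reactants: 10 (S)-6,8-bis(3-methylbut-2-enyl)-7-(triisopropylsilyloxy)flavanone
Product: 11 (S)-7-hydroxy-6,8-diprenylflavanone
Conditions: Bu4NF (1.2 equiv), AcOH (1.5 equiv), THF, 0 °C to rt
Reagents that add atoms: none
Why: Fluoride-mediated desilylation, in which fluoride attacks silicon and frees the 7-phenol while the acetic acid buffer keeps the medium from turning basic, so that retro-oxa-Michael opening of ring C (which would racemise C2) and any reaction of the prenyl groups should be avoided.

**Compound list**
1 | 2,4-dihydroxyacetophenone | CC(=O)c1ccc(O)cc1O | starting material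
2 | 2,4-dihydroxy-3,5-diiodoacetophenone | CC(=O)c1cc(I)c(O)c(I)c1O | intermediate
3 | tributyl(3-methylbut-2-enyl)stannane (tributyl(prenyl)stannane) | CCCC[Sn](CCCC)(CCCC)CC=C(C)C | starting material
4 | 2,4-dihydroxy-3,5-bis(3-methylbut-2-enyl)acetophenone | CC(=O)c1cc(CC=C(C)C)c(O)c(CC=C(C)C)c1O | intermediate
5 | 2-hydroxy-3,5-bis(3-methylbut-2-enyl)-4-(triisopropylsilyloxy)acetophenone | CC(=O)c1cc(CC=C(C)C)c(O[Si](C(C)C)(C(C)C)C(C)C)c(CC=C(C)C)c1O | intermediate
6 | benzyl bromide | BrCc1ccccc1 | starting material
7 | 2-benzyloxy-3,5-bis(3-methylbut-2-enyl)-4-(triisopropylsilyloxy)acetophenone | CC(=O)c1cc(CC=C(C)C)c(O[Si](C(C)C)(C(C)C)C(C)C)c(CC=C(C)C)c1OCc1ccccc1 | intermediate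
8 | 1-[2-benzyloxy-3,5-bis(3-methylbut-2-enyl)-4-(triisopropylsilyloxy)phenyl]-4,4,4-trifluorobutane-1,3-dione | O=C(CC(=O)C(F)(F)F)c1cc(CC=C(C)C)c(O[Si](C(C)C)(C(C)C)C(C)C)c(CC=C(C)C)c1OCc1ccccc1 | intermediate
9 | 1-[2-benzyloxy-3,5-bis(3-methylbut-2-enyl)-4-(triisopropylsilyloxy)phenyl]-2-diazoethanone | [N-]=[N+]=CC(=O)c1cc(CC=C(C)C)c(O[Si](C(C)C)(C(C)C)C(C)C)c(CC=C(C)C)c1OCc1ccccc1 | intermediate
10 | (S)-6,8-bis(3-methylbut-2-enyl)-7-(triisopropylsilyloxy)flavanone | CC(C)=CCc1cc2c(c(CC=C(C)C)c1O[Si](C(C)C)(C(C)C)C(C)C)O[C@H](c1ccccc1)CC2=O | intermediate
11 | (S)-7-hydroxy-6,8-diprenylflavanone | CC(C)=CCc1cc2c(c(CC=C(C)C)c1O)O[C@H](c1ccccc1)CC2=O | target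

**Step count and risks**
Total step count: 7. Longest linear sequence: 7 steps (from 1 to 11).

Steps most likely to fail:

1. Step 6. The ether oxygen may attack the carbenoid to give a five-membered oxonium ylide that undergoes [1,2]-benzyl shift (ring contraction instead of insertion). The carbenoid may also dimerise, and an unsubstituted ketocarbenoid may discriminate the two enantiotopic benzylic hydrogens only weakly. Fallback: set out from 5 and condense it with N,N-dimethylformamide dimethyl acetal (toluene, 90 °C) to the enaminone (E)-3-(dimethylamino)-1-[2-hydroxy-3,5-bis(3-methylbut-2-enyl)-4-(triisopropylsilyloxy)phenyl]prop-2-en-1-one F1. Cyclise this in warm acetic acid, with loss of dimethylamine, to 6,8-bis(3-methylbut-2-enyl)-7-(triisopropylsilyloxy)chromone F2. Then add phenylboronic acid by asymmetric 1,4-addition catalysed by monovalent rhodium ([Rh(OH)(cod)]2 with an electron-poor atropisomeric bisphosphine of the MeO-BIPHEP family, ligand enantiomer chosen for the (S)-product, CH2Cl2/H2O, rt). This comes back to the route at 10, which goes on through step 7.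

2. Step 2. The acidic phenols may consume the allylstannane by protonolysis, the second coupling may stall at the iodide flanked by two oxygens, and allylic transposition during transmetalation may give the branched 1,1-dimethylallyl isomer. Fallback: set out from 1 and C-prenylate the phenoxide directly with prenyl bromide (2.2 equiv) in aqueous KOH at 0 °C to rt, an electrophilic alkylation at C3 and C5 with no cross-coupling. Chromatographic removal of mono- and O-prenylated material comes back to the route at 4; the route then continues with step 3, and steps 1 and 2 are dropped.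

3. Step 4. The hydrogen-bonded phenoxide, flanked by the acyl and a prenyl group, may alkylate slowly, and during the long reaction time phenoxide or carbonate may attack silicon and cause silyl loss or silyl transfer. Fallback: set out from 5 and form the ether by Mitsunobu reaction with benzyl alcohol, PPh3 and diisopropyl azodicarboxylate in THF at 0 °C to rt. This activates the alcohol under neutral conditions instead of the phenoxide under basic ones, and comes back to the route at 7.

**Further compounds**
F1 | step 6 | (E)-3-(dimethylamino)-1-[2-hydroxy-3,5-bis(3-methylbut-2-enyl)-4-(triisopropylsilyloxy)phenyl]prop-2-en-1-one | CN(C)/C=C/C(=O)c1cc(CC=C(C)C)c(O[Si](C(C)C)(C(C)C)C(C)C)c(CC=C(C)C)c1O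
F2 | step 6 | 6,8-bis(3-methylbut-2-enyl)-7-(triisopropylsilyloxy)chromone | O=c1ccoc2c(CC=C(C)C)c(O[Si](C(C)C)(C(C)C)C(C)C)c(CC=C(C)C)cc12
F0 | step 2 | none | none
F0 | step 4 | none | none
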